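A bench chemist has a rule for cedar: charge the reagent above the limiting reagent, here E and X together, and it will see the run through.

| setting | cedar | ash | flask |
|---|---|---|---|
| E | 0.050 M | 0.050 M | 0.050 M |
| X | 0.050 M | 0.050 M | 0.050 M |
| J | 0.15 M | 0.22 M | 0.150 M |
| Z | 0.26 mM | 0.26 mM | 0.26 mM |
| remark | the very flask that is asked about, followed so far | run made earlier |  |
| time |  |  | 50 min |

| run | time / min | X / % | E / % |
|---|---|---|---|
| cedar | 1.33 | 49.0 | 46.6 |
| cedar | 3.00 | 45.8 | 39.1 |
| cedar | 4.00 | 44.3 | 36.2 |
| cedar | 6.00 | 41.4 | 29.9 |
| cedar | 8.00 | 38.4 | 24.0 |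
| cedar | 10.0 | 35.7 | 19.4 |
| ash | 2.00 | 47.8 | 43.8 |
| ash | 5.00 | 42.9 | 32.2 |
| ash | 10.0 | 35.3 | 19.0 |
| ash | 15.0 | 28.7 | 10.5 |
| ash | 20.0 | 23.8 | 5.8 |
| ash | 30.0 | 15.8 | 1.9 |
| ash | 40.0 | 10.0 | 0.8 |

(each reading ± 0.3 percentage points)

- whether the excess of X over E among what is left of the two reaches 80% by 50 min (no / yes)
- the highest excess of X over E among what is left of the two up to 50 min

By that rule cedar looks safe, with J at 1.50 of the E and X charge. But J does two jobs. Part leaves as D and Q, and part merely stands in solution as G, like the holdup in a tank. So we write the balance of J in fractions of the E and X charge, with c the part reacted and g the dissolved G: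

solid J = 1.50 − c − g

We carry the J reserve, the J left, solid or dissolved, as a fraction of the E and X charge when c reaches 1:

reserve = 1.50 − 1 = 0.500

This is the border of the rule: in cedar, solid lasts to full conversion as long as g stays under the reserve.

What do the readings say? At 10.0 min, cedar has X 35.7% and E 19.4%, and ash has 35.3% and 19.0%. They agree within the scatter, so we take g as equal in both. Cedar has then reacted 44.9%, which puts g under:

1.50 − 44.9% = 1.05

That ceiling is above the reserve, so the readings leave the border open. Ash's readings give an excess of 78.5% at 30.0 min and 85.2% at 40.0 min. We assume that cedar goes on like ash and commit to yes, near the time ash's readings pass 80%.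

The forecast says yes, with a top of 92%. Its warning: “Solid could vanish late, after which G declines.”

Cedar gives yes, with a top of 94.6%, and the excess reaches 80% at 31.6 min.

    G + Z + E → Z + D (k = 897 /M²/s)
    G + Z + X → Z + Q (k = 321 /M²/s)
    J ⇌ G, rate k3*(cs3 - [G]) while solid is left; crystals form when [G] > cs3 (solubility = 42.0 mM, k = 0.0177 /s)
    2 Z ⇌ L, settled at all times (K = 37600 /M)

In cedar, J dissolved while E and X reacted: G stood at 0.0369 M at 5.00 min and 0.0417 M at 50.0 min, when J was 10.2% of its own charge and E was 0.189%. At 500 min, g is 0.420, under the reserve of 0.500, and J is 5.33% of its own charge. At twice the dilution the reserve is still 0.500, but of a thinner charge, and the same G would be 0.840 of it; that thin run ended at an excess of 81.9%.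

All runs come from a simulation from invented constants, noise included.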